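## Retrosynthetic overview

1. The epoxide is made last, by peracid epoxidation of the only electron-rich olefin (Z-C3=C4) of a macrocyclic keto-triene. The C1 ketone comes from MnO2 oxidation of an allylic carbinol.
2. The ten-membered carbocycle is closed by ring-closing metathesis between an allyl group on C1 and a 2-methylallyl group on C6; the ring size enforces the Z-olefin.
3. Key disconnection C7–C8: CrCl2 cleaves a 3-(bromomethyl)butenolide by single-electron transfer to a lactone-conjugated allyl radical (radical-polar crossover), which is joined γ-selectively to an unprotected α-angeloyloxy aldehyde. This late union of two complete halves, in place of a ring-closing lactone annulation, sets C7 and C8, turns the butenolide into the α-methylene-γ-lactone and leaves C8–OH free.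
4. The halves: the bromobutenolide comes from acrolein (Brown 2-methylallylation sets C6, then esterification and RCM). The aldehyde comes from an acetaldehyde/2,2-dimethoxyacetaldehyde cross-aldol (sets C9), α-methylenation, angeloylation, allylation and acetal hydrolysis.
5. Ring order: butenolide, then α-methylene-γ-butyrolactone (same ring, olefin transposed in the key step), then the ten-membered ring, then the epoxide.

Assumption: atom labels follow germacranolide numbering (C1 ketone, C3/C4 epoxide with the C15 methyl on C4, C6 lactone O–CH, C7 ring fusion, C8 carbinol, C9 angelate carbon, C10=C14 and C11=C13 methylenes, C12 lactone carbonyl). The target SMILES then reads 3S,4R,6R,7R,8R,9S, with a cis epoxide (from a Z-olefin) and a trans-fused lactone.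

## Route

Step 1
Reactants: 1 acrolein; 2 (2-methylallyl)magnesium chloride
Product: 5 (R)-5-methylhexa-1,5-dien-3-ol, via B-(2-methylallyl)diisopinocampheylborane 3 (not isolated), via borinate ester 4 (not isolated)
Conditions: (+)-Ipc2BOMe, 2, Et2O, −78 to 25 °C; 1, −78 °C; then HOCH2CH2NH2, 25 °C
Reagents that add atoms: (+)-B-methoxydiisopinocampheylborane, COB([C@H]1C[C@H]2C[C@@H]([C@@H]1C)C2(C)C)[C@H]1C[C@H]2C[C@@H]([C@@H]1C)C2(C)C (its boron and isopinocampheyl atoms appear in 3 and 4 only)
Why: Brown allylboration: borane 3 adds to acrolein through a chair Zimmerman–Traxler transition state in which the isopinocampheyl groups select the aldehyde face that gives the (R)-carbinol (future C6), released from 4 by ethanolamine.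

Step 2
Reactants: 5 (R)-5-methylhexa-1,5-dien-3-ol; 6 2-(bromomethyl)acrylic acid
Product: 7 (R)-5-methylhexa-1,5-dien-3-yl 2-(bromomethyl)acrylate
Conditions: DCC, DMAP (5 mol%), CH2Cl2, 0 °C
Reagents that add atoms: none
Why: Steglich esterification acylates the only hydroxyl with retention at C6 and leaves the allylic bromide untouched at 0 °C.

Step 3
Reactants: 7 (R)-5-methylhexa-1,5-dien-3-yl 2-(bromomethyl)acrylate
Product: 8 (R)-3-(bromomethyl)-5-(2-methylallyl)furan-2(5H)-one
Conditions: second-generation Grubbs catalyst RuCl2(=CHPh)(PCy3)(H2IMes) (5 mol%), CH2Cl2 (10 mM), 40 °C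
Reagents that add atoms: none
Why: Ring-closing metathesis between the vinyl and acrylate olefins gives the five-membered butenolide (closure onto the 2-methylallyl olefin would need a four-membered ring), and C6 is not touched.

Step 4
Reactants: 9 acetaldehyde; 10 2,2-dimethoxyacetaldehyde
Product: 11 (S)-3-hydroxy-4,4-dimethoxybutanal
Conditions: (R)-α,α-bis[3,5-bis(trifluoromethyl)phenyl]prolinol (10 mol%), 9 (5 equiv), DMF, 4 °C
Reagents that add atoms: none
Why: Enamine-mediated direct cross-aldol (diarylprolinol catalysis): the acetaldehyde enamine adds to the activated, non-enolisable aldehyde 10 on the face directed by the catalyst hydroxyl, which with the (R)-catalyst gives the (S)-carbinol (future C9).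

Step 5
Reactants: 11 (S)-3-hydroxy-4,4-dimethoxybutanal; 12 formaldehyde
Product: 13 (S)-2-(1-hydroxy-2,2-dimethoxyethyl)prop-2-enal
Conditions: 37% aq. CH2O, pyrrolidine (10 mol%), EtCO2H (10 mol%), i-PrOH, 45 °C
Reagents that add atoms: none
Why: Organocatalytic α-methylenation (Mannich addition of the enamine to the formaldehyde iminium, then β-elimination of the amine) installs C14 and leaves a non-enolisable enal, so the C9 carbinol can no longer dehydrate or epimerise.

Step 6
Reactants: 13 (S)-2-(1-hydroxy-2,2-dimethoxyethyl)prop-2-enal; 14 angelic acid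
Product: 16 (S)-1,1-dimethoxy-3-methylidene-4-oxobutan-2-yl angelate, via mixed anhydride 15 (not isolated)
Conditions: 14, 2,4,6-Cl3C6H2COCl, Et3N, toluene, 25 °C; then 13, DMAP (cat.), 0 to 25 °C
Reagents that add atoms: 2,4,6-trichlorobenzoyl chloride, O=C(Cl)c1c(Cl)cc(Cl)cc1Cl (its aroyl atoms appear in 15 only)
Why: Yamaguchi esterification through mixed anhydride 15 acylates the single hydroxyl with retention at C9 and is the standard way to make angelates without Z-to-E isomerisation to the tiglate.

Step 7
Reactants: 16 (S)-1,1-dimethoxy-3-methylidene-4-oxobutan-2-yl angelate; 17 allylmagnesium bromide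
Product: 20 (2S,4R)-4-hydroxy-1,1-dimethoxy-3-methylidenehept-6-en-2-yl angelate, via B-allyldiisopinocampheylborane 18 (not isolated), via borinate ester 19 (not isolated)
Conditions: (+)-Ipc2BOMe, 17, Et2O, −78 to 25 °C; 16, −78 °C; then HOCH2CH2NH2, 25 °C
Reagents that add atoms: (+)-B-methoxydiisopinocampheylborane, COB([C@H]1C[C@H]2C[C@@H]([C@@H]1C)C2(C)C)[C@H]1C[C@H]2C[C@@H]([C@@H]1C)C2(C)C (its boron and isopinocampheyl atoms appear in 18 and 19 only)
Why: Brown allylboration adds only 1,2 to the enal (ester and acetal are inert to the borane), and reagent control fixes the C1 carbinol as R, a centre that is oxidised in step 11 but kept single so that all later intermediates are single compounds.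

Step 8
Reactants: 20 (2S,4R)-4-hydroxy-1,1-dimethoxy-3-methylidenehept-6-en-2-yl angelate
Product: 21 (2S,4R)-4-hydroxy-3-methylidene-1-oxohept-6-en-2-yl angelate (isolated as its five-membered lactol anomers)
Conditions: 2 M aq. HCl, THF, 0 to 25 °C
Reagents that add atoms: water, O
Why: Acid-catalysed acetal hydrolysis, helped by the γ-hydroxyl that traps the oxocarbenium ion as a cyclic acetal, unveils the C8 aldehyde as its lactol without touching the angelate or either stereocentre.

Step 9
Reactants: 8 (R)-3-(bromomethyl)-5-(2-methylallyl)furan-2(5H)-one; 21 (2S,4R)-4-hydroxy-3-methylidene-1-oxohept-6-en-2-yl angelate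
Product: 24 seco-diene diol (1R,6R,7R,8R,9S), via allylchromium dichloride 22 (not isolated), via chromium alkoxide 23 (not isolated)
Conditions: CrCl2 (8 equiv), THF/DMF 4:1, 25 °C; aq. NH4Cl
Reagents that add atoms: chromium dichloride, Cl[Cr]Cl (its atoms appear in 22 and 23 only)
Why: Divalent chromium reduces the C–Br bond of 8 by single-electron transfer to a butenolide-conjugated allyl radical, which a second CrCl2 captures as the γ-reactive allylchromium 22 (radical-polar crossover Barbier allylation of the Nozaki–Hiyama–Kishi type); 22 attacks the open aldehyde tautomer of 21 through a chair transition state on the butenolide face anti to the C6 side chain (6,7-trans), with the aldehyde chain equatorial (7,8-anti) and anti to the C9 acyloxy group (Felkin–Anh, 8,9-anti), so that C7 and C8 are both set as R and the exocyclic lactone methylene is unveiled.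

Step 10
Reactants: 24 seco-diene diol (1R,6R,7R,8R,9S)
Product: 25 (1R,6R,7R,8R,9S,3Z)-9-angeloyloxy-1,8-dihydroxygermacra-3,10(14),11(13)-trien-6,12-olide
Conditions: second-generation Grubbs catalyst RuCl2(=CHPh)(PCy3)(H2IMes) (15 mol%), 1,4-benzoquinone (30 mol%), toluene (1 mM), 80 °C
Reagents that add atoms: none
Why: Ring-closing metathesis of the allyl and 2-methylallyl termini closes the ten-membered ring, in which only the Z (cis-cyclodecene) trisubstituted olefin is accessible, while the two methylenes flanked by oxygenated or carbonyl carbons react more slowly.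

Step 11
Reactants: 25 (1R,6R,7R,8R,9S,3Z)-9-angeloyloxy-1,8-dihydroxygermacra-3,10(14),11(13)-trien-6,12-olide
Product: 26 (6R,7R,8R,9S,3Z)-9-angeloyloxy-8-hydroxy-1-oxogermacra-3,10(14),11(13)-trien-6,12-olide
Conditions: MnO2 (20 equiv), CH2Cl2, 25 °C
Reagents that add atoms: none
Why: Manganese dioxide oxidises only the allylic C1 carbinol (the C8 carbinol is not allylic), and its neutral surface does not move the β,γ-olefin into conjugation.

Step 12
Reactants: 26 (6R,7R,8R,9S,3Z)-9-angeloyloxy-8-hydroxy-1-oxogermacra-3,10(14),11(13)-trien-6,12-olide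
Product: 27 CNP0348992.4 (3S,4R,6R,7R,8R,9S)-9-angeloyloxy-3,4-epoxy-8-hydroxy-1-oxogermacra-10(14),11(13)-dien-6,12-olide
Conditions: mCPBA (1.1 equiv), NaHCO3, CH2Cl2, 0 °C
Reagents that add atoms: mCPBA, O=C(OO)c1cccc(Cl)c1
Why: Prilezhaev epoxidation attacks only the electron-rich trisubstituted C3=C4 olefin, adds syn to the Z-olefin to give the cis epoxide, and is expected to approach the exposed outer face of the ten-membered ring to give 3S,4R (this facial preference is not verified; see the fallback).

## Compound list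

1 | acrolein | C=CC=O | starting material
2 | (2-methylallyl)magnesium chloride | CC(=C)C[Mg]Cl | starting material
3 | B-(2-methylallyl)diisopinocampheylborane | CC(=C)CB([C@H]1C[C@H]2C[C@@H]([C@@H]1C)C2(C)C)[C@H]1C[C@H]2C[C@@H]([C@@H]1C)C2(C)C | intermediate (not isolated)
4 | diisopinocampheylborinate ester of 5 | C=C[C@H](OB([C@H]1C[C@H]2C[C@@H]([C@@H]1C)C2(C)C)[C@H]1C[C@H]2C[C@@H]([C@@H]1C)C2(C)C)CC(C)=C | intermediate (not isolated)
5 | (R)-5-methylhexa-1,5-dien-3-ol | C=C[C@H](O)CC(C)=C | intermediate
6 | 2-(bromomethyl)acrylic acid | C=C(CBr)C(=O)O | starting material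
7 | (R)-5-methylhexa-1,5-dien-3-yl 2-(bromomethyl)acrylate | C=C[C@H](OC(=O)C(=C)CBr)CC(C)=C | intermediate
8 | (R)-3-(bromomethyl)-5-(2-methylallyl)furan-2(5H)-one | BrCC1=C[C@@H](CC(C)=C)OC1=O | intermediate
9 | acetaldehyde | CC=O | starting material
10 | 2,2-dimethoxyacetaldehyde | COC(OC)C=O | starting material
11 | (S)-3-hydroxy-4,4-dimethoxybutanal | O=CC[C@H](O)C(OC)OC | intermediate
12 | formaldehyde | C=O | starting material
13 | (S)-2-(1-hydroxy-2,2-dimethoxyethyl)prop-2-enal | O=CC(=C)[C@H](O)C(OC)OC | intermediate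
14 | angelic acid, (Z)-2-methylbut-2-enoic acid | C/C=C(/C)C(=O)O | starting material
15 | angelic 2,4,6-trichlorobenzoic anhydride | O=C(OC(=O)c1c(Cl)cc(Cl)cc1Cl)/C(C)=C\C | intermediate (not isolated)
16 | (S)-1,1-dimethoxy-3-methylidene-4-oxobutan-2-yl angelate | O=CC(=C)[C@H](OC(=O)/C(C)=C\C)C(OC)OC | intermediate
17 | allylmagnesium bromide | C=CC[Mg]Br | starting material
18 | B-allyldiisopinocampheylborane | C=CCB([C@H]1C[C@H]2C[C@@H]([C@@H]1C)C2(C)C)[C@H]1C[C@H]2C[C@@H]([C@@H]1C)C2(C)C | intermediate (not isolated)
19 | diisopinocampheylborinate ester of 20 | C=CC[C@@H](OB([C@H]1C[C@H]2C[C@@H]([C@@H]1C)C2(C)C)[C@H]1C[C@H]2C[C@@H]([C@@H]1C)C2(C)C)C(=C)[C@H](OC(=O)/C(C)=C\C)C(OC)OC | intermediate (not isolated)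
20 | (2S,4R)-4-hydroxy-1,1-dimethoxy-3-methylidenehept-6-en-2-yl angelate | C=CC[C@@H](O)C(=C)[C@H](OC(=O)/C(C)=C\C)C(OC)OC | intermediate
21 | (2S,4R)-4-hydroxy-3-methylidene-1-oxohept-6-en-2-yl angelate, open-chain tautomer shown; isolated as the five-membered lactol (both anomers) | C=CC[C@@H](O)C(=C)[C@H](OC(=O)/C(C)=C\C)C=O | intermediate
22 | allylchromium dichloride from 8 (trivalent chromium, σ-bound at C13) | Cl[Cr](Cl)CC1=C[C@@H](CC(C)=C)OC1=O | intermediate (not isolated)
23 | C8 chromium dichloride alkoxide of 24 | C=CC[C@@H](O)C(=C)[C@H](OC(=O)/C(C)=C\C)[C@H](O[Cr](Cl)Cl)[C@H]1C(=C)C(=O)O[C@@H]1CC(C)=C | intermediate (not isolated)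
24 | seco-diene diol (1R,6R,7R,8R,9S): trans-4,5-disubstituted 3-methylidene-γ-butyrolactone with 2-methylallyl on C6 and the C8(OH)–C9(OAng)–C10(=CH2)–C1(OH)–allyl chain on C7 | C=CC[C@@H](O)C(=C)[C@H](OC(=O)/C(C)=C\C)[C@H](O)[C@H]1C(=C)C(=O)O[C@@H]1CC(C)=C | intermediate
25 | (1R,6R,7R,8R,9S,3Z)-9-angeloyloxy-1,8-dihydroxygermacra-3,10(14),11(13)-trien-6,12-olide | C=C1C(=O)O[C@@H]2C/C(C)=C\C[C@@H](O)C(=C)[C@H](OC(=O)/C(C)=C\C)[C@H](O)[C@@H]12 | intermediate
26 | (6R,7R,8R,9S,3Z)-9-angeloyloxy-8-hydroxy-1-oxogermacra-3,10(14),11(13)-trien-6,12-olide | C=C1C(=O)O[C@@H]2C/C(C)=C\CC(=O)C(=C)[C@H](OC(=O)/C(C)=C\C)[C@H](O)[C@@H]12 | intermediate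
27 | CNP0348992.4, (3S,4R,6R,7R,8R,9S)-9-angeloyloxy-3,4-epoxy-8-hydroxy-1-oxogermacra-10(14),11(13)-dien-6,12-olide | C=C1C(=O)O[C@@H]2C[C@@]3(C)O[C@H]3CC(=O)C(=C)[C@H](OC(=O)/C(C)=C\C)[C@H](O)[C@@H]12 | target

## Step count and risks

Total: 12 steps (3 to bromide 8, 5 to aldehyde 21, 4 after their union). Longest linear sequence: 9 steps (steps 4 to 12).

The three steps most likely to fail:

Step 12 (epoxidation). The face of the Z-olefin attacked by the peracid is governed only by the ring conformation and may be the wrong one, and the β,γ-epoxy ketone is sensitive. The fallback sets out from 25, before the C1 oxidation. A reagent-controlled Shi epoxidation (fructose-derived ketone catalyst or its enantiomer, whichever delivers oxygen to the 3S,4R face; KHSO5, K2CO3 buffer, MeCN/H2O, 0 °C) gives the epoxy diol F6. MnO2 then oxidises the allylic C1 carbinol, and the route is rejoined at 27.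

Step 10 (ring-closing metathesis). The strained ten-membered ring may close slowly, and the ruthenium carbene at C3 can instead engage the lactone methylene (eight-membered ring). The fallback sets out from 24. Dimethylamine (THF, 0 °C) adds to the lactone methylene to give the amine adduct F3. As its TsOH salt, F3 undergoes the same metathesis to the ring-closed amine F4. MeI converts F4 into the ammonium iodide F5, and aqueous NaHCO3 eliminates trimethylamine to restore the methylene. The route is rejoined at 25.

Step 9 (key union). The lactol may release its aldehyde too slowly for the organochromium reagent, and the chromium alkoxide next to the angelate could trigger acyl migration or erode Felkin control. The fallback sets out from 8. Borylation (B2pin2, CuCl, LiCl, KOAc, DMF, 25 °C) gives the allylboronate F1. Its Sc(OTf)3-catalysed allylboration of 21 (toluene, 0 °C) is a two-electron allyl transfer through the same closed chair and gives the borate ester F2. Aqueous NaHCO3 work-up cleaves the borate, and the route is rejoined at 24.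

## Further compounds

F1 | step 9 | (R)-5-(2-methylallyl)-3-[(4,4,5,5-tetramethyl-1,3,2-dioxaborolan-2-yl)methyl]furan-2(5H)-one | CC1(C)OB(CC2=C[C@@H](CC(C)=C)OC2=O)OC1(C)C
F2 | step 9 | C8 O-pinacolborate ester of 24 | C=CC[C@@H](O)C(=C)[C@H](OC(=O)/C(C)=C\C)[C@H](OB1OC(C)(C)C(C)(C)O1)[C@H]1C(=C)C(=O)O[C@@H]1CC(C)=C
F3 | step 10 | dimethylamine adduct of 24 at the lactone methylene (C13 amine, C11 epimers) | C=CC[C@@H](O)C(=C)[C@H](OC(=O)/C(C)=C\C)[C@H](O)[C@H]1C(CN(C)C)C(=O)O[C@@H]1CC(C)=C
F4 | step 10 | dimethylamine adduct of 25 (ring-closed, C11 epimers) | CN(C)CC1C(=O)O[C@@H]2C/C(C)=C\C[C@@H](O)C(=C)[C@H](OC(=O)/C(C)=C\C)[C@H](O)[C@@H]12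
F5 | step 10 | trimethylammonium iodide of F4 | C[N+](C)(C)CC1C(=O)O[C@@H]2C/C(C)=C\C[C@@H](O)C(=C)[C@H](OC(=O)/C(C)=C\C)[C@H](O)[C@@H]12.[I-]
F6 | step 12 | (1R,3S,4R,6R,7R,8R,9S)-9-angeloyloxy-3,4-epoxy-1,8-dihydroxygermacra-10(14),11(13)-dien-6,12-olide | C=C1C(=O)O[C@@H]2C[C@@]3(C)O[C@H]3C[C@@H](O)C(=C)[C@H](OC(=O)/C(C)=C\C)[C@H](O)[C@@H]12
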